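**Plan**

- Retrosynthesis: remove the 19 benzyl ethers and two C–Br caps, take the 3-OH of unit 2 back to a C–B bond, then cut ring C of unit 2 at C2–C3 and C4–C4a. Then cut the C4–C6 bond between units 3 and 4 and the C4–aryl bond between unit 1 and ring A of unit 2.
- Forward: (−)-epicatechin gives one perbenzylated building block, used as a C4-activated, C8-bromo-capped electrophile (twice) and as a C8-bromo nucleophile. Friedel–Crafts couplings join units 3 and 4 and attach a phloroglucinol ring (the future ring A of unit 2) to unit 1.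
- Ring C of unit 2 is closed last, from the aryl α-acyloxybenzyl ether of the top half and an (E)-alkenylboronate on C8 of unit 3.
- Enabling feature: in ring C of unit 2 the C4a–C8a–O1–C2 segment is a latent cationic 2-oxadiene (aryl oxocarbenium ion), and C4 carries the trioxygenated ring A of unit 3, which stabilises a cation at C4. Boron on C3 fixes the regiochemistry and later becomes the 3-hydroxyl.
- Stereochemistry: C2 and C3 of units 1, 3 and 4 come from (−)-epicatechin; C4 of units 1 and 3 is set by attack anti to the 3-benzyloxy group; C2, C3 and C4 of unit 2 are set in the key step (chiral counter-anion, E-alkene, pseudo-axial aryl), and C–B goes to C–O with retention.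

Key step: step 15

Remark on the chemistry: which enantiomer of the chiral acid in step 15 matches the two enantiopure partners cannot be predicted; the route is written for the matching one (both are available), and 18 is used as the mixture of its two acetal epimers.

**Route**

Step 1
Reactants: 1 (−)-epicatechin
Product: 2 5,7,3',4'-tetra-O-benzyl-(−)-epicatechin
Conditions: BnBr (4.2 equiv), K2CO3, DMF, 0 °C → rt
Reagents that add atoms: benzyl bromide, BrCc1ccccc1
Why: Williamson etherification of the four phenolic hydroxyls (carbonate does not deprotonate the secondary 3-OH); C2 and C3 are untouched.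

Step 2
Reactants: 2 5,7,3',4'-tetra-O-benzyl-(−)-epicatechin
Product: 3 3,5,7,3',4'-penta-O-benzyl-(−)-epicatechin
Conditions: NaH, BnBr, Bu4NI (cat.), DMF, 0 °C → rt
Reagents that add atoms: benzyl bromide, BrCc1ccccc1
Why: Williamson etherification of the secondary alkoxide; no free phenol is left, so ring opening and epimerisation at C2 cannot occur.

Step 3
Reactants: 3 3,5,7,3',4'-penta-O-benzyl-(−)-epicatechin
Product: 4 4β-(2-ethoxyethoxy)-3,5,7,3',4'-penta-O-benzylepicatechin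
Conditions: 2,3-dichloro-5,6-dicyano-1,4-benzoquinone (DDQ), 2-ethoxyethanol, CH2Cl2, rt
Reagents that add atoms: 2-ethoxyethanol, CCOCCO
Why: benzylic oxidation by hydride abstraction from C4, the cation being stabilised by ring A; the alcohol adds anti to the 3-benzyloxy group and gives the 4β ether.

Step 4
Reactants: 4 4β-(2-ethoxyethoxy)-3,5,7,3',4'-penta-O-benzylepicatechin
Product: 5 8-bromo-4β-(2-ethoxyethoxy)-3,5,7,3',4'-penta-O-benzylepicatechin
Conditions: N-bromosuccinimide, CH2Cl2, −40 → 0 °C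
Reagents that add atoms: N-bromosuccinimide, O=C1CCC(=O)N1Br
Why: electrophilic aromatic bromination at C8, the most nucleophilic carbon of ring A; the bromine caps C8 against self-condensation and is the handle for step 6.

Step 5
Reactants: 3 3,5,7,3',4'-penta-O-benzyl-(−)-epicatechin
Product: 6 8-bromo-3,5,7,3',4'-penta-O-benzylepicatechin
Conditions: N-bromosuccinimide, CH2Cl2, −40 → 0 °C
Reagents that add atoms: N-bromosuccinimide, O=C1CCC(=O)N1Br
Why: the same regioselective electrophilic bromination at C8, which leaves C6 as the only free ring A carbon.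

Step 6
Reactants: 5 8-bromo-4β-(2-ethoxyethoxy)-3,5,7,3',4'-penta-O-benzylepicatechin; 7 (triisopropylsilyl)acetylene
Product: 8 8-[(triisopropylsilyl)ethynyl]-4β-(2-ethoxyethoxy)-3,5,7,3',4'-penta-O-benzylepicatechin
Conditions: PdCl2(MeCN)2 (cat.), 2-dicyclohexylphosphino-2',4',6'-triisopropylbiphenyl (XPhos), Cs2CO3, MeCN, 80 °C
Reagents that add atoms: none
Why: copper-free Sonogashira coupling of the hindered, electron-rich aryl bromide; the base-stable 4-alkoxy group and the benzyl ethers survive.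

Step 7
Reactants: 8 8-[(triisopropylsilyl)ethynyl]-4β-(2-ethoxyethoxy)-3,5,7,3',4'-penta-O-benzylepicatechin; 6 8-bromo-3,5,7,3',4'-penta-O-benzylepicatechin (excess)
Product: 9 deca-O-benzyl-8-[(triisopropylsilyl)ethynyl]epicatechin-(4β→6)-8-bromoepicatechin
Conditions: Me3SiOTf (0.2 equiv), CH2Cl2, −78 → −40 °C; Et3N quench
Reagents that add atoms: none
Why: Friedel–Crafts alkylation in which Me3SiOTf ionises the 4-alkoxy group of 8 and C6 of 6 attacks the C4 cation anti to the 3-benzyloxy group (4β, 3,4-trans); C8 of 6 is blocked by bromine and C8 of 8 by the bulky silylalkyne, so only the 4→6 bond can form.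

Step 8
Reactants: 9 deca-O-benzyl-8-[(triisopropylsilyl)ethynyl]epicatechin-(4β→6)-8-bromoepicatechin
Product: 10 deca-O-benzyl-8-ethynylepicatechin-(4β→6)-8-bromoepicatechin
Conditions: Bu4NF, wet THF, 0 °C → rt
Reagents that add atoms: none
Why: fluoride-induced protodesilylation of the alkynylsilane; benzyl ethers, the aryl bromide and the interflavan bond are inert.

Step 9
Reactants: 10 deca-O-benzyl-8-ethynylepicatechin-(4β→6)-8-bromoepicatechin
Product: 11 deca-O-benzyl-8-[(E)-2-(4,4,5,5-tetramethyl-1,3,2-dioxaborolan-2-yl)vinyl]epicatechin-(4β→6)-8-bromoepicatechin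
Conditions: pinacolborane, Cp2Zr(H)Cl (cat.), Et3N (cat.), THF, 50 °C
Reagents that add atoms: pinacolborane, CC1(C)OBOC1(C)C
Why: zirconium-catalysed hydroboration of the terminal alkyne; syn addition of H–B with boron on the terminal carbon gives the E-alkenylboronate, and the aryl bromide does not react.

Step 10
Reactants: 12 3,5-bis(benzyloxy)phenol
Product: 13 [3,5-bis(benzyloxy)phenoxy]triisopropylsilane
Conditions: iPr3SiCl, imidazole, DMF, rt
Reagents that add atoms: chlorotriisopropylsilane, CC(C)[Si](Cl)(C(C)C)C(C)C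
Why: O-silylation of the phenol; the bulky silyl group marks the oxygen that becomes O1 of unit 2 and screens the two ring carbons next to it.

Step 11
Reactants: 5 8-bromo-4β-(2-ethoxyethoxy)-3,5,7,3',4'-penta-O-benzylepicatechin; 13 [3,5-bis(benzyloxy)phenoxy]triisopropylsilane (excess)
Product: 14 8-bromo-3,5,7,3',4'-penta-O-benzyl-4β-[2,6-bis(benzyloxy)-4-(triisopropylsilyloxy)phenyl]epicatechin
Conditions: Me3SiOTf (0.2 equiv), CH2Cl2, −78 → −40 °C; Et3N quench
Reagents that add atoms: none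
Why: Friedel–Crafts alkylation of 13 by the C4 cation of 5, anti to the 3-benzyloxy group (4β); attack should go to the carbon between the two benzyloxy groups, para to the silyloxy group, because the silyl group shields both carbons beside it.

Step 12
Reactants: 14 8-bromo-3,5,7,3',4'-penta-O-benzyl-4β-[2,6-bis(benzyloxy)-4-(triisopropylsilyloxy)phenyl]epicatechin
Product: 15 8-bromo-3,5,7,3',4'-penta-O-benzyl-4β-[2,6-bis(benzyloxy)-4-hydroxyphenyl]epicatechin
Conditions: Bu4NF, AcOH, THF, 0 °C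
Reagents that add atoms: none
Why: buffered fluoride cleavage of the aryl silyl ether frees only the phenol para to unit 1.

Step 13
Reactants: 16 3,4-bis(benzyloxy)benzaldehyde
Product: 17 chloro[3,4-bis(benzyloxy)phenyl]methyl pivalate (racemic)
Conditions: pivaloyl chloride, ZnCl2 (cat.), CH2Cl2, 0 °C → rt; used crude
Reagents that add atoms: pivaloyl chloride, CC(C)(C)C(Cl)=O
Why: Lewis acid catalysed addition of an acyl chloride across the aldehyde C=O gives the α-chloroalkyl ester.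

Step 14
Reactants: 15 8-bromo-3,5,7,3',4'-penta-O-benzyl-4β-[2,6-bis(benzyloxy)-4-hydroxyphenyl]epicatechin; 17 chloro[3,4-bis(benzyloxy)phenyl]methyl pivalate
Product: 18 aryl α-pivaloyloxybenzyl ether of 15 (mixed acyl acetal; both epimers at the acetal carbon)
Conditions: Cs2CO3, DMF, 0 °C; filtration through Et3N-deactivated silica
Reagents that add atoms: none
Why: O-alkylation of the phenoxide by the ionisable α-chloroalkyl ester (the reaction type used to make acyloxyalkyl aryl ethers); the hindered pivaloyl carbonyl resists acyl transfer.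

Step 15
Reactants: 18 aryl α-pivaloyloxybenzyl ether of 15; 11 deca-O-benzyl-8-[(E)-2-(pinacolboryl)vinyl]epicatechin-(4β→6)-8-bromoepicatechin (1.2 equiv)
Product: 21 nonadeca-O-benzyl-8-bromoepicatechin-(4β→6)-[3-deoxy-3α-(pinacolboryl)epicatechin]-(4β→8)-epicatechin-(4β→6)-8-bromoepicatechin, via aryl oxocarbenium ion 19 (not isolated), via benzylic cation 20 (not isolated)
Conditions: 3,3'-bis(2,4,6-triisopropylphenyl)-1,1'-binaphthyl-2,2'-diyl N-triflylphosphoramide (C51H57F3NO5PS, 10 mol %; the matching enantiomer, see remark), 5 Å molecular sieves, toluene/CH2Cl2, −60 → −30 °C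
Reagents that add atoms: none
Why: Proposed new method: the chiral acid ionises the acyl acetal at the pivalate (a better leaving group than the aryloxide), so both acetal epimers give the same planar E-oxocarbenium ion 19 paired with the chiral anion; the boron-bearing alkene carbon of 11 attacks C2 because the charge then develops at C4, benzylic to the 2,4,6-trioxygenated ring A of unit 3 and β to boron, and cation 20 is captured by the ortho carbon C4a of the aryl ether (6-exo-trig Friedel–Crafts closure, overall a formal [4+2] of a cationic 2-oxadiene with an alkene). The closest known reaction type is the Lewis acid promoted oxa-Povarov reaction of aryl oxocarbenium ions with styrenes, together with chiral Brønsted acid catalysed Povarov and Prins reactions; new here are the alkenylboronate as 2π partner and the control by a chiral counter-anion. C2 and C3 are set in the C–C bond-forming event: the counter-anion selects the face of 19, and the E geometry of 11 with the bulky 2,6-dioxygenated aryl group exo (endo it would clash with the ring bearing the 5-benzyloxy group) puts boron endo, which gives the 2,3-cis relation. C4 is set in the ring closure by the substrate: the unit 3 aryl group takes the pseudo-axial position anti to the C3–B bond and away from the peri 5-benzyloxy group, so 3,4-trans should result even if 20 rotates. The step needs attack of the alkene through C3 and not C4 (secured by boron on C3 and the aryl donor on C4), the 4→6 connectivity of units 1 and 2 (only the oxygen para to unit 1 is free, and closure at either of its two equivalent ortho carbons gives the same ring), and attack of the alkene instead of a ring carbon on 19 (the most nucleophilic free ring carbons, C8 of units 1 and 4, carry bromine).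

Step 16
Reactants: 21 nonadeca-O-benzyl-8-bromoepicatechin-(4β→6)-[3-deoxy-3α-(pinacolboryl)epicatechin]-(4β→8)-epicatechin-(4β→6)-8-bromoepicatechin
Product: 22 nonadeca-O-benzyl-8-bromoepicatechin-(4β→6)-epicatechin-(4β→8)-epicatechin-(4β→6)-8-bromoepicatechin (free 3-OH in unit 2)
Conditions: 30% H2O2, aq NaOH, THF, 0 °C → rt
Reagents that add atoms: hydrogen peroxide, OO
Why: peroxide oxidation of the secondary alkylboronate (1,2-shift of carbon from boron to oxygen) goes with retention, so the 3α-boron becomes the 3α-hydroxyl of a 2,3-cis unit; no free phenol is present to be oxidised.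

Step 17
Reactants: 22 nonadeca-O-benzyl-8-bromoepicatechin-(4β→6)-epicatechin-(4β→8)-epicatechin-(4β→6)-8-bromoepicatechin
Product: 23 epicatechin-(4β→6)-epicatechin-(4β→8)-epicatechin-(4β→6)-epicatechin (target, CNP0120618.1)
Conditions: H2 (1 atm), Pd(OH)2/C, Et3N, THF/MeOH/H2O, rt, under argon on work-up
Reagents that add atoms: none
Why: hydrogenolysis cleaves the 19 benzyl ethers and, with Et3N present, the two aryl C–Br bonds; no stereocenter is touched.

**Compound list**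

1 | (−)-epicatechin, (2R,3R) | Oc1cc(O)c2c(c1)O[C@H](c1ccc(O)c(O)c1)[C@H](O)C2 | starting material
2 | 5,7,3',4'-tetra-O-benzyl-(−)-epicatechin | c9ccccc9COc1cc(OCc9ccccc9)c2c(c1)O[C@H](c1ccc(OCc9ccccc9)c(OCc9ccccc9)c1)[C@H](O)C2 | intermediate
3 | 3,5,7,3',4'-penta-O-benzyl-(−)-epicatechin | c9ccccc9COc1cc(OCc9ccccc9)c2c(c1)O[C@H](c1ccc(OCc9ccccc9)c(OCc9ccccc9)c1)[C@H](OCc9ccccc9)C2 | intermediate
4 | 4β-(2-ethoxyethoxy)-penta-O-benzylepicatechin (4-alkoxy trans to 3-OBn) | c9ccccc9COc1cc(OCc9ccccc9)c2c(c1)O[C@H](c1ccc(OCc9ccccc9)c(OCc9ccccc9)c1)[C@H](OCc9ccccc9)[C@H]2OCCOCC | intermediate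
5 | 8-bromo-4β-(2-ethoxyethoxy)-penta-O-benzylepicatechin | c9ccccc9COc1cc(OCc9ccccc9)c2c(c1Br)O[C@H](c1ccc(OCc9ccccc9)c(OCc9ccccc9)c1)[C@H](OCc9ccccc9)[C@H]2OCCOCC | intermediate
6 | 8-bromo-penta-O-benzylepicatechin | c9ccccc9COc1cc(OCc9ccccc9)c2c(c1Br)O[C@H](c1ccc(OCc9ccccc9)c(OCc9ccccc9)c1)[C@H](OCc9ccccc9)C2 | intermediate
7 | (triisopropylsilyl)acetylene | C#C[Si](C(C)C)(C(C)C)C(C)C | starting material
8 | 8-[(triisopropylsilyl)ethynyl]-4β-(2-ethoxyethoxy)-penta-O-benzylepicatechin | c9ccccc9COc1cc(OCc9ccccc9)c2c(c1C#C[Si](C(C)C)(C(C)C)C(C)C)O[C@H](c1ccc(OCc9ccccc9)c(OCc9ccccc9)c1)[C@H](OCc9ccccc9)[C@H]2OCCOCC | intermediate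
9 | deca-O-benzyl-8-[(triisopropylsilyl)ethynyl]epicatechin-(4β→6)-8-bromoepicatechin | c9ccccc9COc1cc(OCc9ccccc9)c2c(c1C#C[Si](C(C)C)(C(C)C)C(C)C)O[C@H](c1ccc(OCc9ccccc9)c(OCc9ccccc9)c1)[C@H](OCc9ccccc9)[C@H]2c1c(OCc9ccccc9)c(Br)c3c(c1OCc9ccccc9)C[C@@H](OCc9ccccc9)[C@@H](c1ccc(OCc9ccccc9)c(OCc9ccccc9)c1)O3 | intermediate
10 | deca-O-benzyl-8-ethynylepicatechin-(4β→6)-8-bromoepicatechin | c9ccccc9COc1cc(OCc9ccccc9)c2c(c1C#C)O[C@H](c1ccc(OCc9ccccc9)c(OCc9ccccc9)c1)[C@H](OCc9ccccc9)[C@H]2c1c(OCc9ccccc9)c(Br)c3c(c1OCc9ccccc9)C[C@@H](OCc9ccccc9)[C@@H](c1ccc(OCc9ccccc9)c(OCc9ccccc9)c1)O3 | intermediate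
11 | deca-O-benzyl-8-[(E)-2-(pinacolboryl)vinyl]epicatechin-(4β→6)-8-bromoepicatechin | c9ccccc9COc1cc(OCc9ccccc9)c2c(c1/C=C/B3OC(C)(C)C(C)(C)O3)O[C@H](c1ccc(OCc9ccccc9)c(OCc9ccccc9)c1)[C@H](OCc9ccccc9)[C@H]2c1c(OCc9ccccc9)c(Br)c3c(c1OCc9ccccc9)C[C@@H](OCc9ccccc9)[C@@H](c1ccc(OCc9ccccc9)c(OCc9ccccc9)c1)O3 | intermediate
12 | 3,5-bis(benzyloxy)phenol | Oc1cc(OCc2ccccc2)cc(OCc2ccccc2)c1 | starting material
13 | [3,5-bis(benzyloxy)phenoxy]triisopropylsilane | CC(C)[Si](Oc1cc(OCc2ccccc2)cc(OCc2ccccc2)c1)(C(C)C)C(C)C | intermediate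
14 | 8-bromo-penta-O-benzyl-4β-[2,6-bis(benzyloxy)-4-(triisopropylsilyloxy)phenyl]epicatechin | c9ccccc9COc1cc(OCc9ccccc9)c2c(c1Br)O[C@H](c1ccc(OCc9ccccc9)c(OCc9ccccc9)c1)[C@H](OCc9ccccc9)[C@H]2c1c(OCc9ccccc9)cc(O[Si](C(C)C)(C(C)C)C(C)C)cc1OCc9ccccc9 | intermediate
15 | 8-bromo-penta-O-benzyl-4β-[2,6-bis(benzyloxy)-4-hydroxyphenyl]epicatechin | c9ccccc9COc1cc(OCc9ccccc9)c2c(c1Br)O[C@H](c1ccc(OCc9ccccc9)c(OCc9ccccc9)c1)[C@H](OCc9ccccc9)[C@H]2c1c(OCc9ccccc9)cc(O)cc1OCc9ccccc9 | intermediate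
16 | 3,4-bis(benzyloxy)benzaldehyde | O=Cc1ccc(OCc2ccccc2)c(OCc2ccccc2)c1 | starting material
17 | chloro[3,4-bis(benzyloxy)phenyl]methyl pivalate (racemic) | CC(C)(C)C(=O)OC(Cl)c1ccc(OCc2ccccc2)c(OCc2ccccc2)c1 | intermediate
18 | aryl α-pivaloyloxybenzyl ether of 15 (both acetal epimers) | c9ccccc9COc1cc(OCc9ccccc9)c2c(c1Br)O[C@H](c1ccc(OCc9ccccc9)c(OCc9ccccc9)c1)[C@H](OCc9ccccc9)[C@H]2c1c(OCc9ccccc9)cc(OC(OC(=O)C(C)(C)C)c3ccc(OCc9ccccc9)c(OCc9ccccc9)c3)cc1OCc9ccccc9 | intermediate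
19 | aryl oxocarbenium ion from 18 (cationic 2-oxadiene) | c9ccccc9COc1cc(OCc9ccccc9)c2c(c1Br)O[C@H](c1ccc(OCc9ccccc9)c(OCc9ccccc9)c1)[C@H](OCc9ccccc9)[C@H]2c1c(OCc9ccccc9)cc([O+]=Cc3ccc(OCc9ccccc9)c(OCc9ccccc9)c3)cc1OCc9ccccc9 | intermediate (not isolated)
20 | benzylic cation after C2–C3 bond formation (C2-aryl and C3-boron in the relation that gives 2,3-cis) | c9ccccc9COc1cc(OCc9ccccc9)c2c(c1Br)O[C@H](c1ccc(OCc9ccccc9)c(OCc9ccccc9)c1)[C@H](OCc9ccccc9)[C@H]2c1c(OCc9ccccc9)cc(O[C@H](c3ccc(OCc9ccccc9)c(OCc9ccccc9)c3)[C@H](B4OC(C)(C)C(C)(C)O4)[CH+]c5c(OCc9ccccc9)cc(OCc9ccccc9)c6c5O[C@H](c7ccc(OCc9ccccc9)c(OCc9ccccc9)c7)[C@H](OCc9ccccc9)[C@H]6c5c(OCc9ccccc9)c(Br)c6c(c5OCc9ccccc9)C[C@@H](OCc9ccccc9)[C@@H](c7ccc(OCc9ccccc9)c(OCc9ccccc9)c7)O6)cc1OCc9ccccc9 | intermediate (not isolated)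
21 | protected tetramer 3-boronate (unit 2: 2α-aryl, 3α-pinacolboryl, 4β-aryl) | c9ccccc9COc1cc(OCc9ccccc9)c2c(c1Br)O[C@H](c1ccc(OCc9ccccc9)c(OCc9ccccc9)c1)[C@H](OCc9ccccc9)[C@H]2c1c(OCc9ccccc9)cc2c(c1OCc9ccccc9)[C@H](c1c(OCc9ccccc9)cc(OCc9ccccc9)c3c1O[C@H](c1ccc(OCc9ccccc9)c(OCc9ccccc9)c1)[C@H](OCc9ccccc9)[C@H]3c1c(OCc9ccccc9)c(Br)c3c(c1OCc9ccccc9)C[C@@H](OCc9ccccc9)[C@@H](c1ccc(OCc9ccccc9)c(OCc9ccccc9)c1)O3)[C@@H](B4OC(C)(C)C(C)(C)O4)[C@@H](c1ccc(OCc9ccccc9)c(OCc9ccccc9)c1)O2 | intermediate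
22 | protected tetramer with free 3α-OH in unit 2 | c9ccccc9COc1cc(OCc9ccccc9)c2c(c1Br)O[C@H](c1ccc(OCc9ccccc9)c(OCc9ccccc9)c1)[C@H](OCc9ccccc9)[C@H]2c1c(OCc9ccccc9)cc2c(c1OCc9ccccc9)[C@H](c1c(OCc9ccccc9)cc(OCc9ccccc9)c3c1O[C@H](c1ccc(OCc9ccccc9)c(OCc9ccccc9)c1)[C@H](OCc9ccccc9)[C@H]3c1c(OCc9ccccc9)c(Br)c3c(c1OCc9ccccc9)C[C@@H](OCc9ccccc9)[C@@H](c1ccc(OCc9ccccc9)c(OCc9ccccc9)c1)O3)[C@@H](O)[C@@H](c1ccc(OCc9ccccc9)c(OCc9ccccc9)c1)O2 | intermediate
23 | epicatechin-(4β→6)-epicatechin-(4β→8)-epicatechin-(4β→6)-epicatechin | Oc1cc(O)c2c(c1)O[C@H](c1ccc(O)c(O)c1)[C@H](O)[C@H]2c1c(O)cc2c(c1O)[C@H](c1c(O)cc(O)c3c1O[C@H](c1ccc(O)c(O)c1)[C@H](O)[C@H]3c1c(O)cc3c(c1O)C[C@@H](O)[C@@H](c1ccc(O)c(O)c1)O3)[C@@H](O)[C@@H](c1ccc(O)c(O)c1)O2 | target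

**Summary**

Total step count: 17. Longest linear sequence: 11 steps (steps 1, 2, 3, 4, 6, 7, 8, 9, 15, 16, 17).

Steps most likely to fail:

1. Step 15 (Proposed new method). What may go wrong: loss of boron from cation 20 before the ring closes (alkenylation instead of annulation), protodeboronation of 11 by the acid, poor facial selectivity at oxocarbenium ion 19 or the 2,3-trans mode of addition, or attack of a ring carbon on 19. Fallback with known chemistry, in which ring C of unit 2 is taken from epicatechin instead of being built: it sets out from 4, 5 and 6. Me3SiOTf-catalysed coupling of 5 with 6 gives deca-O-benzyl-8-bromoepicatechin-(4β→6)-8-bromoepicatechin F1. Oxidation of F1 with DDQ and 2-ethoxyethanol places the leaving group on C4 of its lower unit and gives the dimeric electrophile F2. Coupling of 4 with an excess of 6 gives deca-O-benzylepicatechin-(4β→6)-8-bromoepicatechin F3, whose free C8 in the upper unit is its most nucleophilic carbon. Me3SiOTf-catalysed coupling of F2 with F3 gives the eicosa-O-benzyl tribromo tetramer F4 (new 4β→8 bond anti to the 3-benzyloxy group), and hydrogenolysis as in step 17 comes back to the route at 23.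

2. Step 11. What may go wrong: attack of the C4 cation at a ring carbon next to the silyloxy group instead of the carbon between the two benzyloxy groups, which would lead to the 4→8 connectivity of units 1 and 2. Fallback: it sets out from 5. Coupling with an excess of phloroglucinol (Me3SiOTf, THF/CH2Cl2) gives the 4β-(2,4,6-trihydroxyphenyl) compound F5; the ring is symmetric, so no regiochemical question arises. iPr3SiCl and imidazole silylate only the unhindered para hydroxyl to give the mono-silyl ether F6. BnBr and K2CO3 then benzylate the two flanking hydroxyls, and the fallback comes back to the route at 14.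

3. Step 14 (with the reagent 17 it needs). What may go wrong: incomplete formation of 17 from an electron-rich aldehyde, C-alkylation of the ambident phenoxide, acyl transfer from the pivalate to the phenoxide, or hydrolysis of the acyl acetal on isolation. Fallback: it sets out from 15 and 16. Aldehyde 16, benzotriazole and SOCl2 give 1-{chloro[3,4-bis(benzyloxy)phenyl]methyl}benzotriazole F7. The sodium phenoxide of 15 (NaH, THF) is O-alkylated by it to the aryloxy(benzotriazol-1-yl)methane F8, a stable N,O-acetal. The acid of step 15, then used in a stoichiometric amount, ionises F8 with loss of benzotriazole, and the fallback comes back to the route at 19.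

**Further compounds**

F1 | step 15 | deca-O-benzyl-8-bromoepicatechin-(4β→6)-8-bromoepicatechin | c9ccccc9COc1cc(OCc9ccccc9)c2c(c1Br)O[C@H](c1ccc(OCc9ccccc9)c(OCc9ccccc9)c1)[C@H](OCc9ccccc9)[C@H]2c1c(OCc9ccccc9)c(Br)c3c(c1OCc9ccccc9)C[C@@H](OCc9ccccc9)[C@@H](c1ccc(OCc9ccccc9)c(OCc9ccccc9)c1)O3
F2 | step 15 | F1 with a 4β-(2-ethoxyethoxy) group on the lower unit | c9ccccc9COc1cc(OCc9ccccc9)c2c(c1Br)O[C@H](c1ccc(OCc9ccccc9)c(OCc9ccccc9)c1)[C@H](OCc9ccccc9)[C@H]2c1c(OCc9ccccc9)c(Br)c3c(c1OCc9ccccc9)[C@H](OCCOCC)[C@@H](OCc9ccccc9)[C@@H](c1ccc(OCc9ccccc9)c(OCc9ccccc9)c1)O3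
F3 | step 15 | deca-O-benzylepicatechin-(4β→6)-8-bromoepicatechin | c9ccccc9COc1cc(OCc9ccccc9)c2c(c1)O[C@H](c1ccc(OCc9ccccc9)c(OCc9ccccc9)c1)[C@H](OCc9ccccc9)[C@H]2c1c(OCc9ccccc9)c(Br)c3c(c1OCc9ccccc9)C[C@@H](OCc9ccccc9)[C@@H](c1ccc(OCc9ccccc9)c(OCc9ccccc9)c1)O3
F4 | step 15 | eicosa-O-benzyl-8-bromoepicatechin-(4β→6)-8-bromoepicatechin-(4β→8)-epicatechin-(4β→6)-8-bromoepicatechin | c9ccccc9COc1cc(OCc9ccccc9)c2c(c1Br)O[C@H](c1ccc(OCc9ccccc9)c(OCc9ccccc9)c1)[C@H](OCc9ccccc9)[C@H]2c1c(OCc9ccccc9)c(Br)c2c(c1OCc9ccccc9)[C@H](c1c(OCc9ccccc9)cc(OCc9ccccc9)c3c1O[C@H](c1ccc(OCc9ccccc9)c(OCc9ccccc9)c1)[C@H](OCc9ccccc9)[C@H]3c1c(OCc9ccccc9)c(Br)c3c(c1OCc9ccccc9)C[C@@H](OCc9ccccc9)[C@@H](c1ccc(OCc9ccccc9)c(OCc9ccccc9)c1)O3)[C@@H](OCc9ccccc9)[C@@H](c1ccc(OCc9ccccc9)c(OCc9ccccc9)c1)O2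
F5 | step 11 | 8-bromo-penta-O-benzyl-4β-(2,4,6-trihydroxyphenyl)epicatechin | c9ccccc9COc1cc(OCc9ccccc9)c2c(c1Br)O[C@H](c1ccc(OCc9ccccc9)c(OCc9ccccc9)c1)[C@H](OCc9ccccc9)[C@H]2c1c(O)cc(O)cc1O
F6 | step 11 | 8-bromo-penta-O-benzyl-4β-[2,6-dihydroxy-4-(triisopropylsilyloxy)phenyl]epicatechin | c9ccccc9COc1cc(OCc9ccccc9)c2c(c1Br)O[C@H](c1ccc(OCc9ccccc9)c(OCc9ccccc9)c1)[C@H](OCc9ccccc9)[C@H]2c1c(O)cc(O[Si](C(C)C)(C(C)C)C(C)C)cc1O
F7 | step 14 | 1-{chloro[3,4-bis(benzyloxy)phenyl]methyl}-1H-benzotriazole (racemic) | ClC(n1nnc2ccccc12)c1ccc(OCc2ccccc2)c(OCc2ccccc2)c1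
F8 | step 14 | aryloxy(benzotriazol-1-yl)[3,4-bis(benzyloxy)phenyl]methane from 15 (both epimers) | c9ccccc9COc1cc(OCc9ccccc9)c2c(c1Br)O[C@H](c1ccc(OCc9ccccc9)c(OCc9ccccc9)c1)[C@H](OCc9ccccc9)[C@H]2c1c(OCc9ccccc9)cc(OC(n3nnc4ccccc34)c3ccc(OCc9ccccc9)c(OCc9ccccc9)c3)cc1OCc9ccccc9
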